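**Strategy.** The dihydrofuran (O1–C2–C3–C3a=C7a) with its exocyclic tertiary carbinol is traced back to an isomeric 3-hydroxy-dihydropyran in which the carbinol carbon is still a ring atom (O1–Cquat–CH(OH)–CH2–C3a=C7a). Activating that secondary hydroxyl lets O1 shift from the quaternary carbon to the neighbouring CH, and water opens the epoxonium ion at the tertiary carbon. One operation thus contracts the ring and sets both side-chain stereocentres by double inversion; it exploits the vicinal O1/C2/carbinol-carbon array. The pyranol comes from 6-endo opening of a nerol-derived epoxide on a dearomatised acylphloroglucinol, built by Claisen cyclisation from an enantioenriched methyl(prenyl)malonate.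

Key step: step 11

Assumption: enolisable di- and tricarbonyl compounds are drawn as one tautomer, and the sense of induction in step 3 is taken by analogy with other allylic bromides in this catalyst system (if it is opposite, the (S,S)-catalyst is used and nothing else changes).

Step 1
Reactants: 1 2,2,5-trimethyl-1,3-dioxane-4,6-dione (methyl Meldrum's acid); 2 2,2-diphenylethanol
Product: 3 3-(2,2-diphenylethoxy)-2-methyl-3-oxopropanoic acid (racemic)
Conditions: toluene, 110 °C
Reagents that add atoms: none
Why: Alcoholysis of a Meldrum's acid (ring opening with loss of acetone) should give the malonic half ester, whose methine is configurationally labile so that no stereocentre matters yet.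

Step 2
Reactants: 3 3-(2,2-diphenylethoxy)-2-methyl-3-oxopropanoic acid
Product: 4 1-tert-butyl 3-(2,2-diphenylethyl) 2-methylpropanedioate
Conditions: isobutylene (excess), H2SO4 (cat.), CH2Cl2, sealed vessel, 20 °C
Reagents that add atoms: 2-methylpropene, C=C(C)C
Why: Acid-catalysed addition of the carboxylic acid to isobutylene (tert-butyl ester formation) should give the mixed malonate with two esters of very different size and lability.

Step 3
Reactants: 4 1-tert-butyl 3-(2,2-diphenylethyl) 2-methylpropanedioate
Product: 5 1-tert-butyl 3-(2,2-diphenylethyl) (R)-2-methyl-2-(3-methylbut-2-en-1-yl)propanedioate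
Conditions: prenyl bromide (3 equiv), (R,R)-3,4,5-trifluorophenyl-NAS bromide (5 mol%), 50% aq. KOH, toluene, −40 °C
Reagents that add atoms: 1-bromo-3-methylbut-2-ene (prenyl bromide), BrCC=C(C)C
Why: Asymmetric phase-transfer alkylation of an α-methyl mixed malonate, in which the enolate is alkylated inside the ion pair with the C2-symmetric N-spiro binaphthyl ammonium cation that tells the tert-butyl from the diphenylethyl ester side, should set the quaternary carbon (later C7) as (R).

Step 4
Reactants: 5 1-tert-butyl 3-(2,2-diphenylethyl) (R)-2-methyl-2-(3-methylbut-2-en-1-yl)propanedioate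
Product: 6 (S)-2-[(2,2-diphenylethoxy)carbonyl]-2,5-dimethylhex-4-enoic acid
Conditions: 85% aq. H3PO4, toluene, 25 °C
Reagents that add atoms: none
Why: Mild alkyl–oxygen (AAL1) cleavage of the tert-butyl ester should leave the primary ester, the prenyl olefin and the quaternary stereocentre untouched.

Step 5
Reactants: 6 (S)-2-[(2,2-diphenylethoxy)carbonyl]-2,5-dimethylhex-4-enoic acid
Product: 7 2,2-diphenylethyl (R)-2-(chlorocarbonyl)-2,5-dimethylhex-4-enoate
Conditions: 1-chloro-N,N,2-trimethylprop-1-en-1-amine (1.2 equiv), CH2Cl2, 0 → 20 °C; concentrated and used crude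
Reagents that add atoms: 1-chloro-N,N,2-trimethylprop-1-en-1-amine, CC(C)=C(Cl)N(C)C
Why: Acid chloride formation with an α-chloroenamine runs under neutral conditions without HCl, so the prenyl group and the ester should survive, and a quaternary malonyl chloride cannot form a ketene.

Step 6
Reactants: 7 2,2-diphenylethyl (R)-2-(chlorocarbonyl)-2,5-dimethylhex-4-enoate; 8 5-methylhexane-2,4-dione
Product: 10 (S)-3,5-dihydroxy-6-methyl-6-(3-methylbut-2-en-1-yl)-2-(2-methylpropanoyl)cyclohexa-2,4-dien-1-one, via triketo ester 9 (not isolated)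
Conditions: 8 (2 equiv), LDA (4 equiv), THF, 0 °C; 7, −78 °C; LDA (2 equiv), −78 → 50 °C; then 1 M HCl
Reagents that add atoms: none
Why: The 1,3-dianion of the β-diketone is C-acylated at its terminal methyl carbon, and the resulting 3,5,7-triketo ester should close by an intramolecular Claisen (Dieckmann-type, 6-exo-trig) condensation of the central carbanion onto the ester, as in polyketide-type acylphloroglucinol synthesis; the aldol mode is blocked by the quaternary carbon, whose configuration is untouched and which now distinguishes C7a from C6.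

Step 7
Reactants: 11 nerol, (Z)-3,7-dimethylocta-2,6-dien-1-ol
Product: 12 [(2R,3S)-3-methyl-3-(4-methylpent-3-en-1-yl)oxiran-2-yl]methanol
Conditions: Ti(OiPr)4 (5 mol%), D-(−)-diethyl tartrate (7 mol%), t-BuOOH (2 equiv), 4 Å MS, CH2Cl2, −20 °C
Reagents that add atoms: tert-butyl hydroperoxide, CC(C)(C)OO
Why: Katsuki–Sharpless asymmetric epoxidation is directed by the allylic hydroxyl to the 2,3-olefin only, and D-(−)-tartrate should deliver oxygen to the face of the (Z)-olefin that gives the (2R,3S)-epoxide.

Step 8
Reactants: 12 [(2R,3S)-3-methyl-3-(4-methylpent-3-en-1-yl)oxiran-2-yl]methanol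
Product: 13 (2S,3S)-3-methyl-3-(4-methylpent-3-en-1-yl)oxirane-2-carbaldehyde
Conditions: TEMPO (10 mol%), PhI(OAc)2 (1.1 equiv), CH2Cl2, 20 °C
Reagents that add atoms: none
Why: Oxoammonium (TEMPO/PhI(OAc)2) oxidation of the primary alcohol should stop at the aldehyde and spare epoxide and olefin; the α-carbon is an epoxide carbon and does not epimerise (the descriptor change at C2 is only a CIP effect).

Step 9
Reactants: 10 (S)-3,5-dihydroxy-6-methyl-6-(3-methylbut-2-en-1-yl)-2-(2-methylpropanoyl)cyclohexa-2,4-dien-1-one; 13 (2S,3S)-3-methyl-3-(4-methylpent-3-en-1-yl)oxirane-2-carbaldehyde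
Product: 16 (2R,3R,8R)-3,7-dihydroxy-2,8-dimethyl-8-(3-methylbut-2-en-1-yl)-2-(4-methylpent-3-en-1-yl)-6-(2-methylpropanoyl)-3,4-dihydro-2H-chromen-5(8H)-one, via alkylidene trione 14 (not isolated), via epoxy enol 15 (not isolated)
Conditions: Hantzsch ester (1.1 equiv), L-proline (10 mol%), CH2Cl2, 25 °C; then 1,1,1,3,3,3-hexafluoropropan-2-ol, CSA (0.3 equiv), 0 °C
Reagents that add atoms: none
Why: Three-component reductive alkylation (Knoevenagel condensation at C3a, the only acidic CH2, then transfer hydrogenation of the alkylidene by the Hantzsch ester) joins C3a to the epoxide-bearing CH2, and acid should then trigger Markovnikov 6-endo-tet epoxide opening by the free C7a enol oxygen (the C4 oxygen is tied up in the chelate with the isobutyryl group) at the tertiary carbon with inversion while the secondary C–O bond is retained, which sets (2R,3R) in the new dihydropyran.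

Step 10
Reactants: 16 (2R,3R,8R)-3,7-dihydroxy-2,8-dimethyl-8-(3-methylbut-2-en-1-yl)-2-(4-methylpent-3-en-1-yl)-6-(2-methylpropanoyl)-3,4-dihydro-2H-chromen-5(8H)-one
Product: 17 (2R,3R,6R,8S)-3-hydroxy-2,8-dimethyl-6,8-bis(3-methylbut-2-en-1-yl)-2-(4-methylpent-3-en-1-yl)-6-(2-methylpropanoyl)-3,4-dihydro-2H-chromene-5,7(6H,8H)-dione
Conditions: prenyl acetate (1.3 equiv), Pd(PPh3)4 (5 mol%), Et3N (1.2 equiv), THF, 40 °C
Reagents that add atoms: 3-methylbut-2-en-1-yl acetate (prenyl acetate), CC(=O)OCC=C(C)C
Why: Tsuji–Trost allylation of the acidic triketone, in which the π-prenyl-palladium cation is attacked at its unsubstituted terminus by C-6 of the chromene (O-allylation is reversible under Pd) on the face of the flat enolate anti to the larger C-8 substituent (prenyl versus methyl, 1,3-diaxial-type contact), should give the trans-diprenyl (6R) isomer.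

Step 11
Reactants: 17 (2R,3R,6R,8S)-3-hydroxy-2,8-dimethyl-6,8-bis(3-methylbut-2-en-1-yl)-2-(4-methylpent-3-en-1-yl)-6-(2-methylpropanoyl)-3,4-dihydro-2H-chromene-5,7(6H,8H)-dione
Product: 19 (2S,5R,7S)-2-[(2S)-2-hydroxy-6-methylhept-5-en-2-yl]-7-methyl-5,7-bis(3-methylbut-2-en-1-yl)-5-(2-methylpropanoyl)-2,3-dihydro-1-benzofuran-4,6(5H,7H)-dione, via secondary triflate 18 (not isolated)
Conditions: Tf2O (1.2 equiv), 2,6-lutidine (3 equiv), CH2Cl2, −78 °C; then THF–H2O, NaHCO3, −78 → 20 °C
Reagents that add atoms: water, O; trifluoromethanesulfonic anhydride, O=S(=O)(OS(=O)(=O)C(F)(F)F)C(F)(F)F (its triflyl group is carried only by the non-isolated triflate 18)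
Why: Triflation of the equatorial hydroxyl at pyran C-3 places the leaving group antiperiplanar to the ring bond O1–C-2, so O1 should displace triflate from C-3 with inversion (a 1,2-oxygen shift through a bridged epoxonium ion, driven by transfer of the positive charge to the tertiary carbon C-2), and water then opens the epoxonium at that tertiary carbon with inversion. The closest known reactions are the sulfonate- or fluorinating-agent-induced contractions of 3-hydroxy-2,2-dialkylchromans and 3-sulfonyloxytetrahydropyrans to 2-(1-hydroxyalkyl)dihydrobenzofurans and tetrahydrofurans. The five-membered ring O1–C2–C3–C3a=C7a closes by intramolecular SN2 attack of O1 (3-exo-tet neighbouring-group attack, then ring opening of the three-membered ion), not by a new C–C bond. Both new stereocentres are set stereospecifically by the substrate: pyran C-3 becomes furan C-2 and pyran C-2 becomes the carbinol carbon, each with one inversion, so (2R,3R) should give (2S) with an (S)-carbinol. The step needs O1 participation to win over elimination to the 2H-pyran, 1,2-alkyl shift and capture by the side-chain olefin; the fixed antiperiplanar geometry, the hindered base and the low temperature are meant to secure this.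

**Compound list**

1 | 2,2,5-trimethyl-1,3-dioxane-4,6-dione (methyl Meldrum's acid) | CC1C(=O)OC(C)(C)OC1=O | starting material
2 | 2,2-diphenylethanol | OCC(c1ccccc1)c1ccccc1 | starting material
3 | 3-(2,2-diphenylethoxy)-2-methyl-3-oxopropanoic acid (racemic) | CC(C(=O)O)C(=O)OCC(c1ccccc1)c1ccccc1 | intermediate
4 | 1-tert-butyl 3-(2,2-diphenylethyl) 2-methylpropanedioate | CC(C(=O)OC(C)(C)C)C(=O)OCC(c1ccccc1)c1ccccc1 | intermediate
5 | 1-tert-butyl 3-(2,2-diphenylethyl) (R)-2-methyl-2-(3-methylbut-2-en-1-yl)propanedioate | CC(C)(C)OC(=O)[C@](C)(CC=C(C)C)C(=O)OCC(c1ccccc1)c1ccccc1 | intermediate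
6 | (S)-2-[(2,2-diphenylethoxy)carbonyl]-2,5-dimethylhex-4-enoic acid | OC(=O)[C@](C)(CC=C(C)C)C(=O)OCC(c1ccccc1)c1ccccc1 | intermediate
7 | 2,2-diphenylethyl (R)-2-(chlorocarbonyl)-2,5-dimethylhex-4-enoate | ClC(=O)[C@](C)(CC=C(C)C)C(=O)OCC(c1ccccc1)c1ccccc1 | intermediate
8 | 5-methylhexane-2,4-dione | CC(=O)CC(=O)C(C)C | starting material
9 | 2,2-diphenylethyl (S)-2,5-dimethyl-2-(6-methyl-3,5-dioxoheptanoyl)hex-4-enoate (open-chain triketo ester) | CC(C)C(=O)CC(=O)CC(=O)[C@](C)(CC=C(C)C)C(=O)OCC(c1ccccc1)c1ccccc1 | intermediate (not isolated)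
10 | (S)-3,5-dihydroxy-6-methyl-6-(3-methylbut-2-en-1-yl)-2-(2-methylpropanoyl)cyclohexa-2,4-dien-1-one | CC(C)C(=O)C1=C(O)C=C(O)[C@](C)(CC=C(C)C)C1=O | intermediate
11 | nerol, (Z)-3,7-dimethylocta-2,6-dien-1-ol | CC(C)=CCC/C(C)=C\CO | starting material
12 | [(2R,3S)-3-methyl-3-(4-methylpent-3-en-1-yl)oxiran-2-yl]methanol | OC[C@H]1O[C@@]1(C)CCC=C(C)C | intermediate
13 | (2S,3S)-3-methyl-3-(4-methylpent-3-en-1-yl)oxirane-2-carbaldehyde | O=C[C@H]1O[C@@]1(C)CCC=C(C)C | intermediate
14 | Knoevenagel adduct of 10 and 13: exocyclic alkylidene at C3a (E/Z mixture), quaternary ring carbon and epoxide carbons as in 10 and 13 | CC(C)C(=O)C1=C(O)[C@@](C)(CC=C(C)C)C(=O)C(=C[C@H]2O[C@@]2(C)CCC=C(C)C)C1=O | intermediate (not isolated)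
15 | (S)-3,5-dihydroxy-6-methyl-6-(3-methylbut-2-en-1-yl)-4-{[(2R,3S)-3-methyl-3-(4-methylpent-3-en-1-yl)oxiran-2-yl]methyl}-2-(2-methylpropanoyl)cyclohexa-2,4-dien-1-one | CC(C)C(=O)C1=C(O)C(C[C@H]2O[C@@]2(C)CCC=C(C)C)=C(O)[C@](C)(CC=C(C)C)C1=O | intermediate (not isolated)
16 | (2R,3R,8R)-3,7-dihydroxy-2,8-dimethyl-8-(3-methylbut-2-en-1-yl)-2-(4-methylpent-3-en-1-yl)-6-(2-methylpropanoyl)-3,4-dihydro-2H-chromen-5(8H)-one (drawn tautomer; C-8 has the spatial arrangement of C-7 in 19) | CC(C)=CCC[C@]1(C)[C@H](O)CC2=C(O1)[C@](C)(CC=C(C)C)C(O)=C(C(=O)C(C)C)C2=O | intermediate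
17 | (2R,3R,6R,8S)-3-hydroxy-2,8-dimethyl-6,8-bis(3-methylbut-2-en-1-yl)-2-(4-methylpent-3-en-1-yl)-6-(2-methylpropanoyl)-3,4-dihydro-2H-chromene-5,7(6H,8H)-dione | CC(C)=CCC[C@]1(C)[C@H](O)CC2=C(O1)[C@](C)(CC=C(C)C)C(=O)[C@](CC=C(C)C)(C(=O)C(C)C)C2=O | intermediate
18 | 3-O-trifluoromethanesulfonate of 17 (same configuration at all four centres) | CC(C)=CCC[C@]1(C)[C@H](OS(=O)(=O)C(F)(F)F)CC2=C(O1)[C@](C)(CC=C(C)C)C(=O)[C@](CC=C(C)C)(C(=O)C(C)C)C2=O | intermediate (not isolated)
19 | (2S,5R,7S)-2-[(2S)-2-hydroxy-6-methylhept-5-en-2-yl]-7-methyl-5,7-bis(3-methylbut-2-en-1-yl)-5-(2-methylpropanoyl)-2,3-dihydro-1-benzofuran-4,6(5H,7H)-dione | CC(C)=CCC[C@](C)(O)[C@@H]1CC2=C(O1)[C@](C)(CC=C(C)C)C(=O)[C@](CC=C(C)C)(C(=O)C(C)C)C2=O | target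

**Totals.** Total step count: 11. Longest linear sequence: 9 steps (steps 1–6, 9, 10, 11).

**Steps most likely to fail**

Step 11 (ring contraction). After triflation the ionisation may bypass O1, because a vinylogous-ester oxygen is a weak neighbouring group. It could then end in elimination towards the 2H-pyran, in a 1,2-alkyl shift, or in capture of the cationic centre by the distal side-chain olefin. The fallback sets out from 10 and 13 and returns at 19, giving up the six-membered precursor. The reductive alkylation of step 9 is run without the acid stage, and epoxy enol 15 is treated with K2CO3 in MeOH. The C7a enolate oxygen should then open the epoxide in the 5-exo-tet mode at the secondary carbon with inversion. This should give the des-prenyl dihydrofuran carbinol F1 with the same (2S, carbinol S) configuration. Prenylation of F1 at C5 under the conditions of step 10 then leads to 19.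

Step 10 (C-prenylation). Facial discrimination at the planar enolate may be poor, since methyl and prenyl at the neighbouring quaternary carbon differ little in size. The nucleophile may also attack the substituted terminus of the π-prenyl unit. The fallback sets out from 16 and returns at 17, and replaces substrate control by reagent control in two operations. Allylation with allyl acetate, Pd2(dba)3 and the enantiomer of the DACH-phenyl bis(2-diphenylphosphinobenzamide) ligand that matches the substrate should give the 6-allyl compound F2. Cross-metathesis of F2 with 2-methyl-2-butene (second-generation Grubbs catalyst) converts allyl into prenyl and gives 17. The prenyl groups already present are degenerate under these conditions.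

Step 9 (reductive alkylation and 6-endo cyclisation). The epoxy aldehyde or alkylidene trione 14 may be consumed before hydride transfer, by epoxide opening or by Michael addition of a second molecule of 10. Separately, any epoxide opening that occurs in the 5-exo mode gives the des-prenyl form of the final ring with the same configuration, so that material converges on 19 after step 10. The fallback sets out from 12 and 10 and returns at 16, separating C–C bond formation from cyclisation. Alcohol 12 is converted with I2, PPh3 and imidazole into the epoxy iodide F3. The dianion of 10 (K2CO3, DMF) is C-alkylated at C3a by F3 to give 15, now isolated. Compound 15 is then cyclised with CSA in hexafluoropropan-2-ol to 16.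

**Further compounds**

F1 | step 11 | (2S,7R)-6-hydroxy-2-[(2S)-2-hydroxy-6-methylhept-5-en-2-yl]-7-methyl-7-(3-methylbut-2-en-1-yl)-5-(2-methylpropanoyl)-2,3-dihydro-1-benzofuran-4(7H)-one (drawn tautomer) | CC(C)=CCC[C@](C)(O)[C@@H]1CC2=C(O1)[C@](C)(CC=C(C)C)C(O)=C(C(=O)C(C)C)C2=O
F2 | step 10 | (2R,3R,6R,8S)-3-hydroxy-2,8-dimethyl-8-(3-methylbut-2-en-1-yl)-2-(4-methylpent-3-en-1-yl)-6-(2-methylpropanoyl)-6-(prop-2-en-1-yl)-3,4-dihydro-2H-chromene-5,7(6H,8H)-dione | CC(C)=CCC[C@]1(C)[C@H](O)CC2=C(O1)[C@](C)(CC=C(C)C)C(=O)[C@](CC=C)(C(=O)C(C)C)C2=O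
F3 | step 9 | (2S,3S)-2-(iodomethyl)-3-methyl-3-(4-methylpent-3-en-1-yl)oxirane | IC[C@H]1O[C@@]1(C)CCC=C(C)C
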